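**Vessel and clock.** In the stirred vessel electrophile and nucleophile make target, and target drains to over-reaction product. Judge each flask by how many target lives lie between its last making of target and its end.

| flask | electrophile | nucleophile | remark | time |
|---|---|---|---|---|
| autumn | 18 mM | 16.2 mM | run made earlier |  |
| midnight | 9 mM | 16.2 mM | run made earlier |  |
| dusk | 14 mM | 16.2 mM | run made earlier |  |
| Monday's | 18 mM | 16.2 mM (fed, over 5.0 h) | all else is in the flask from the start; the feed brings no volume worth counting | 6.0 h |
| Friday's | 18 mM | 16.2 mM | everything together at the start | 6.0 h |
| Sunday's | 18 mM (fed, over 5.0 h) | 16.2 mM | all else is in the flask from the start; the feed brings no volume worth counting | 6.0 h |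
| Saturday's | 18 mM (fed, over 80 min) | 16.2 mM | all else is in the flask from the start; the feed brings no volume worth counting | 6.0 h |

- autumn (time / h: target / %, over-reaction product / %, electrophile / %): 0.667: 21, 11, 58; 1.33: 16, 26, 50; 2.00: 11, 33, 44; 3.00: 5, 42, 37; 4.00: 3, 42, 34
- midnight (time / h: target / %, over-reaction product / %, electrophile / %): 0.417: 29, 8, 61; 0.667: 29, 14, 49; 1.33: 26, 35, 32; 2.50: 15, 58, 22; 5.00: 6, 78, 12
- dusk (time / h: target / %, over-reaction product / %, electrophile / %): 0.417: 27, 4, 65; 1.33: 21, 28, 43; 2.00: 12, 41, 40; 3.00: 7, 49, 34; 5.00: 2, 57, 29

(each reading ± 1.5 percentage points)

- the numbers in the tables scatter with a standard deviation of 1.5 percentage points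

- the best flask by share of target in target plus over-reaction product; "all alike" if 1.5 percentage points covers them all (Monday's / Friday's / Sunday's / Saturday's / all alike)
- share of target in target plus over-reaction product at the end, Monday's
- share of target in target plus over-reaction product at the end, Friday's
- share of target in target plus over-reaction product at the end, Sunday's
- share of target in target plus over-reaction product at the end, Saturday's

**Two readings.** In the autumn run, target plus over-reaction product stops near 45.0%. Take the ceiling as 45.0%, which charges two nucleophiles for each unit made; nucleophile is then the limiting reagent. In the same run c(target) falls from 16% to 5% between 1.33 h and 3.00 h. This gives 1.44 h, the target life: the time in which c(target) falls by a factor e once making stops. Making still ran during those readings, so treat this reading as an upper value.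

**Early extreme.** Friday's repeats the autumn recipe. Assume making is over at 4.00 h, with target at 3%. By 6.0 h target stands at 0.745%, a share of 1.66%.

**Late extreme.** In Monday's, assume each fed nucleophile reacts at once. The feed lasts longer than the life, so c(target) levels at making rate times life, 12.9%. The last 1.00 h brings it to 6.44%, a share of 14.3%.

**Between them.** Saturday's feed ends before the autumn run's last reading, so place Saturday's near Friday's. Place Sunday's above Saturday's, since its feed runs longer. Commit to Monday's as best.

**The forecast.** It parts from this reckoning at the top, naming Sunday's with 13%, against 10% for Monday's, 4% for Friday's and 6% for Saturday's, and it adds that “the Sunday/Monday order is uncertain”.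

**The result.** The best flask is Monday's: Monday's 13.4%, Friday's 1.46%, Sunday's 6.57%, Saturday's 2.05%.

    target → over-reaction product (k = 2.70 × 10⁻⁴ /s)
    nucleophile + acid set free ⇌ protonated nucleophile, settled at all times (K = 71000 /M)
    electrophile + nucleophile → acid set free + target (k = 0.0230 /M/s)
    2 electrophile → self-condensation product (k = 0.00140 /M/s)

**Target's clock.** In Friday's, target's half-life by its loss to over-reaction product alone is 0.71 h, short against the 6.0 h, and at the end target is made at 0.515 of the rate it is used up. Monday's stops less than one life after its feed, and its target goes from 7.61% to 5.52% in that time. Sunday's also stops 1.00 h after its feed, and its target goes from 5.55% to 2.98% in that time.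

(All runs come from a simulation with constants of no real substance; noise was put on by code.)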